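The constants used here are invented.

Start with the easy step: in the first hours each intermediate only piles up, so count what each charge hands over.

| flask | substrate | partner | temperature | time | remark |
|---|---|---|---|---|---|
| birch | 0.013 M | 9.10 mM | 5 °C | 2.5 d |  |
| alder | 0.013 M | 9.10 mM | −25 °C | 2.5 d |  |
| oak | 0.013 M | 9.10 mM |  | 2.5 d | at −25 °C until 40 h, from then on at 5 °C |

    substrate → open intermediate (k1 = 0.044 h⁻¹, Ea1 = 92.0 kJ mol⁻¹)
    open intermediate + second intermediate → target (k2 = 1.8 L mol⁻¹ h⁻¹, Ea2 = 62.0 kJ mol⁻¹)
    2 open intermediate → homo product (k3 = 0.96 L mol⁻¹ h⁻¹, Ea3 = 58.0 kJ mol⁻¹)
    substrate + target ⇌ idle adduct, settled at all times (K4 = 190 L mol⁻¹, ΔH4 = −29.0 kJ mol⁻¹)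
    partner → second intermediate (k5 = 0.19 h⁻¹, Ea5 = 85.0 kJ mol⁻¹)
    (constants at 5 °C)

* which flask leads in share of target in all that became target or homo product ("all alike" within 1.5 percentage points) (birch / alder / oak / all alike)
* share of target in all that became target or homo product, birch
* share of target in all that became target or homo product, alder
* share of target in all that became target or homo product, oak

- percent here means substrate units held: one homo product or idle adduct counts as two
- what is said of target includes idle adduct
- two of one species on the left: rate k times its square, two consumed each time
- the list of constants is for 5 °C, to be carried to other temperatures by the activation energies and enthalpies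
- in an amount of target, one idle adduct counts as one target

**Start ratio.** Here is the quick number you asked for. Write the early opened fraction of substrate as the opening constant times time. Write the released partner, as a fraction of the substrate charge, as its release constant times time times the charge ratio. Time cancels between them. Target units over substrate units in homo product are the target constant over twice the homo constant, times the second intermediate's fraction over the open intermediate's. For birch's temperature this gives 2.83: call it the start ratio. The start share of target in birch is that ratio over one plus the ratio, so 73.9%.

**Powers of ten.** Carry it to alder in logarithms. Opening speeds up 120 between the two temperatures, which is 2.08 decades for 92.0 kJ mol⁻¹. The net barrier of the ratio is −3.00 kJ mol⁻¹, so the cold adds 0.0681 decades to the 0.452 of birch. That makes 0.520 decades, a ratio of 3.31, and a share of 76.8% for alder.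

**Where it stops.** The reckoning needs partner still in hand. In alder its life is 448 h, longer than the run of 2.5 d, so commit to 76.8% there. In birch the life is 5.26 h, shorter than the run. In oak it is shorter than the warm stretch of 20.0 h. Expect both of those flasks below the start share, with alder ahead, and put no figure on them.

**The forecast.** The forecast gives 54% for birch, 76% for alder and 58% for oak, with alder leading, on the ground that “the partner's release slows less than the substrate's opening”. It differs from my alder figure by 0.80 percentage points.

**Result.** The simulation gives 54.4% for birch, 76.1% for alder and 60.2% for oak, with alder leading, so the forecast held.

**Partner gap.** Alder keeps 87% of its partner and ends at 76.1%. The start share of 73.9% belongs to the early hours of birch; at the end birch has 0% of its partner left and stands at 54.4%. The using up of partner is the main reason why birch stands no higher: with that using up taken away, birch reaches 91.2%. The neighbour of birch charged with 0.022 M of substrate has a start ratio of 1.67, so a start share of 62.5% for its early hours; at the end, with 0% of its partner left, it stands at 40.5%.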